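The trap in a racemate is to read left-handed product against a ceiling of half, the 50.0% that the left-handed substrate brings. Here a single-handed free catalyst is proposed to turn both substrates, with the partner, into their products.

| flask | left-handed substrate | right-handed substrate | partner | free catalyst | temperature | remark | time |
|---|---|---|---|---|---|---|---|
| green | 0.77 M | 0.77 M | 3 equiv | 0.11 mol% | 70 °C | the very flask that is asked about, followed so far |  |
| grey | 0.77 M | 0.77 M | 3 equiv | 0.055 mol% | 70 °C | run made earlier |  |
| flask | 0.77 M | 0.77 M | 3.00 equiv | 0.11 mol% | 70 °C |  | 50 min |

| green: time / min | green: left-handed product / % | grey: time / min | grey: left-handed product / % |
|---|---|---|---|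
| 3.00 | 32 | 0.200 | 0 |
| 6.00 | 43 | 0.417 | 3 |
| 12.0 | 50 | 0.667 | 10 |
| 20.0 | 52 | 1.33 | 17 |
| 40.0 | 55 | 2.50 | 21 |

(scatter of a reading: 2 percentage points)

- maple: at 50 min add free catalyst, 100% of the amount charged, then wait 50 min
- oak: at 50 min take out 90% of the left-handed product then present, then wait 50 min
- elm: change nothing and wait 50 min more
- birch: at 50 min raise the temperature by 10 K, then wait 50 min

- free catalyst is single-handed; left-handed substrate and right-handed substrate are mirror images of each other, charged as a racemate, each of them at the stated concentration
- left-handed product that was removed still counts
- steps that have been proposed: partner + free catalyst + left-handed substrate -> free catalyst + left-handed product; partner + free catalyst + right-handed substrate -> free catalyst + right-handed product; left-handed substrate <-> right-handed substrate; partner + free catalyst -> spent catalyst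
- the earlier runs do not show what temperature does; that part of a forecast is a guess
- additions bring no volume worth counting

1. left-handed product, in percent of the left-handed substrate and right-handed substrate together first charged, at 50 min
2. which option adds most left-handed product ("none" when 2 percentage points or less is all one gets) (maple / oak / elm / birch / none)
3. left-handed product present, with what was taken out counted in, in percent of the left-handed substrate and right-handed substrate together first charged, after maple
4. left-handed product present, with what was taken out counted in, in percent of the left-handed substrate and right-handed substrate together first charged, after elm

I take two extremes. If the substrates never interconvert, left-handed product cannot pass 50.0%. If they interconvert freely, and the catalyst and partner last (dynamic kinetic resolution), the substrate is used up, and the end reading equals the left share λ. I define λ as left-handed product divided by left-handed plus right-handed product; 50.0% is its zero, the value for a catalyst without preference.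

The green run's last reading, 55% at 40.0 min, stands above the first extreme, so the substrates do interconvert. The two products together cannot pass the charge, so λ is at least this reading. That gives a floor of the left share, read with the scatter of 2 percentage points: 55.0%. On the floor, the green stall means an empty flask; above it, substrate remains.

The grey run slows early. It gains 7 points from 0.667 min to 1.33 min, then 4 points over the longer span to 2.50 min, a slower pace, while its left-handed product stands at 21%. So I read the green stall as dying catalyst, with the flask between the extremes. I commit to about 55% now, little from waiting, and maple as best.

The forecast gives 56% now, 1 point above mine, maple as best, 62% after maple and 58% after elm: “Fresh catalyst consumes that pool plus further flux, so maple wins.”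

The flask gives 54.4% now. The best option is maple, which adds 6.1 points and reaches 60.4%; elm adds 0.18 points and reaches 54.6%.

    partner + free catalyst + left-handed substrate → free catalyst + left-handed product (k = 4.80 L² mol⁻² s⁻¹, Ea = 50.0 kJ mol⁻¹)
    partner + free catalyst + right-handed substrate → free catalyst + right-handed product (k = 2.70 L² mol⁻² s⁻¹, Ea = 38.0 kJ mol⁻¹)
    left-handed substrate ⇌ right-handed substrate (k = 0.00470 s⁻¹, Ea = 110 kJ mol⁻¹)
    partner + free catalyst → spent catalyst (k = 0.00140 L mol⁻¹ s⁻¹, Ea = 82.0 kJ mol⁻¹)
    (constants at 70 °C)

In this flask the substrates relax towards each other, by that step alone, with a half-life of 1.23 min, shorter than the 1.91 min by which half of the left-handed step's turnover up to 50 min is done. At 50.0 min they stand level at 5.49% and 5.51%, with 98.8% of the catalyst spent. The left share in this flask is then 61.1%, above the floor, with 11.0% of substrate still standing. The neighbour with 1.20 equiv of partner holds 37.4% of left-handed product and 22.1% of right-handed product, so its left share also stands above the floor, at 62.9%.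

The data come from a simulation with constants of no real substance, noise included.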